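**Strategy.** Everything rests on cutting the C2–O1 bond of the dihydrobenzofuran. The free para-hydroxyl of ring A is conjugated with benzylic C2. Acid can therefore expel the C2 hydroxyl and flatten C2 into a para-quinone methide. The C7a phenol of ring B then adds, which closes the five-membered ring, forms C2–O1 and places the C2 aryl trans to the C3 hydroxymethyl (C9) in one operation. Only C3 must be built enantioselectively. The precursor is an open 1,2-diarylpropane-1,3-diol with both phenols free and a C5 bromide for the late Heck coupling. Its C3 is fixed by an Evans aldol whose C2 outcome is irrelevant.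

Key step: step 10

Numbering: O1, C2, C3, C3a, C7a of the dihydrobenzofuran, C9 = CH2OH carbon, ring A = guaiacyl ring on C2, ring B = benzo ring; the open-chain precursors carry the same labels.

Remark: the target is read as the (2R,3S) trans isomer, and the boron enolate of the arylacetyl imide is assumed to follow the usual syn-selective facial sense, which calls for the (R)-4-benzyl auxiliary.

**Step 1**
Reactants: 1 4-bromo-2-methoxyphenol
Product: 2 4-bromo-2-iodo-6-methoxyphenol
Conditions: I2 (1.05 equiv), KI, NaOH (aq), MeOH, 0 °C → rt; then dilute HCl, Na2S2O3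
Reagents that add atoms: iodine, [I][I]
Why: Electrophilic aromatic iodination of the phenoxide, whose para position is blocked by bromine, so the only strongly activated site is the free ortho carbon, the future C3a.

**Step 2**
Reactants: 2 4-bromo-2-iodo-6-methoxyphenol
Product: 3 2-(allyloxy)-5-bromo-1-iodo-3-methoxybenzene
Conditions: allyl bromide, K2CO3, DMF, rt
Reagents that add atoms: allyl bromide, C=CCBr
Why: Williamson ether synthesis giving an allyl ether that withstands carbonate, hydroxide, boron triflate and borohydride and can later be removed without acid or hydrogen, either of which would endanger the benzylic alcohol or the aryl bromide.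

**Step 3**
Reactants: 3 2-(allyloxy)-5-bromo-1-iodo-3-methoxybenzene; 4 diethyl malonate
Product: 5 diethyl 2-[2-(allyloxy)-5-bromo-3-methoxyphenyl]propanedioate
Conditions: CuI (10 mol %), 2-picolinic acid (20 mol %), Cs2CO3 (3 equiv), 1,4-dioxane, rt → 45 °C
Reagents that add atoms: none
Why: Copper-catalysed Ullmann–Hurtley-type C-arylation of a malonate, which near room temperature engages only the aryl iodide, so the C5 bromide is kept for the Heck coupling.

**Step 4**
Reactants: 5 diethyl 2-[2-(allyloxy)-5-bromo-3-methoxyphenyl]propanedioate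
Product: 7 2-[2-(allyloxy)-5-bromo-3-methoxyphenyl]acetic acid, via arylmalonic acid 6 (not isolated)
Conditions: NaOH (aq), EtOH, reflux; then HCl to pH 1, 70 °C
Reagents that add atoms: sodium hydroxide, [Na+].[OH-]
Why: Saponification followed by thermal decarboxylation of the arylmalonic acid, the usual end of a malonic ester synthesis, which the aryl allyl ether and the aryl bromide tolerate.

**Step 5**
Reactants: 7 2-[2-(allyloxy)-5-bromo-3-methoxyphenyl]acetic acid; 8 (R)-4-benzyl-1,3-oxazolidin-2-one
Product: 10 (R)-3-{2-[2-(allyloxy)-5-bromo-3-methoxyphenyl]acetyl}-4-benzyl-1,3-oxazolidin-2-one, via mixed pivalic anhydride 9 (not isolated)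
Conditions: PivCl, Et3N, THF, −20 °C; then LiCl, 8, −20 °C → rt
Reagents that add atoms: pivaloyl chloride, CC(C)(C)C(=O)Cl (its atoms are carried only by 9)
Why: N-acylation of the oxazolidinone through a mixed anhydride with LiCl activation, which avoids both the ketene-prone arylacetyl chloride and any strong base.

**Step 6**
Reactants: 11 vanillin
Product: 12 4-(allyloxy)-3-methoxybenzaldehyde
Conditions: allyl bromide, K2CO3, DMF, rt
Reagents that add atoms: allyl bromide, C=CCBr
Why: Williamson ether synthesis that gives ring A the same protecting group as ring B, so that one later operation frees both phenols.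

**Step 7**
Reactants: 10 (R)-3-{2-[2-(allyloxy)-5-bromo-3-methoxyphenyl]acetyl}-4-benzyl-1,3-oxazolidin-2-one; 12 4-(allyloxy)-3-methoxybenzaldehyde
Product: 14 (R)-3-{(2R,3R)-2-[2-(allyloxy)-5-bromo-3-methoxyphenyl]-3-[4-(allyloxy)-3-methoxyphenyl]-3-hydroxypropanoyl}-4-benzyl-1,3-oxazolidin-2-one, via Z boron enolate 13 (not isolated)
Conditions: Bu2BOTf (1.2 equiv), Et3N (1.4 equiv), CH2Cl2, −78 → 0 °C; 12, −78 → 0 °C; pH 7 buffer, MeOH, 30% H2O2, 0 °C
Reagents that add atoms: dibutylboron triflate, CCCCB(CCCC)OS(=O)(=O)C(F)(F)F (its boron fragment is carried only by 13)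
Why: Evans syn aldol reaction in which soft enolisation gives the Z boron enolate 13, which reacts through a chair-like Zimmerman–Traxler transition state on the enolate face turned away from the benzyl group of the (R)-auxiliary, so that C3 (the α-carbon, R in the imide) is set by the auxiliary, while the syn carbinol centre C2 formed alongside is of no consequence because step 10 erases it, and minor diastereomers are removed by chromatography before the auxiliary is cleaved.

**Step 8**
Reactants: 14 the syn aldol imide
Product: 15 (1R,2S)-2-[2-(allyloxy)-5-bromo-3-methoxyphenyl]-1-[4-(allyloxy)-3-methoxyphenyl]propane-1,3-diol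
Conditions: LiBH4, MeOH (1 equiv per hydride reagent), THF/Et2O, 0 °C
Reagents that add atoms: none
Why: Reductive cleavage of the imide, a standard auxiliary removal that turns the acyl carbon into C9 at 0 °C without touching the α-stereocentre, the bromide or the allyl ethers, the C3 descriptor changing from R to S only because the substituent priorities change.

**Step 9**
Reactants: 15 the bis(allyl ether) diol
Product: 16 (1R,2S)-2-(5-bromo-2-hydroxy-3-methoxyphenyl)-1-(4-hydroxy-3-methoxyphenyl)propane-1,3-diol (tetraol: two phenols, two alcohols)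
Conditions: Pd(PPh3)4 (5 mol %), morpholine (10 equiv), THF, rt, argon
Reagents that add atoms: none
Why: Tsuji–Trost-type deallylation in which zerovalent palladium ionises both aryl allyl ethers at room temperature and morpholine takes up the allyl groups, under conditions that are neither acidic nor reducing and too mild for oxidative addition into the electron-rich aryl bromide.

**Step 10**
Reactants: 16 (1R,2S)-2-(5-bromo-2-hydroxy-3-methoxyphenyl)-1-(4-hydroxy-3-methoxyphenyl)propane-1,3-diol
Product: 18 4-[(2R,3S)-5-bromo-3-(hydroxymethyl)-7-methoxy-2,3-dihydro-1-benzofuran-2-yl]-2-methoxyphenol, via para-quinone methide 17 (not isolated)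
Conditions: p-TsOH·H2O (10 mol %), MeCN (0.01 M), 0 °C → rt, argon; NaHCO3 quench
Reagents that add atoms: none
Why: The acid protonates the C2 hydroxyl and water leaves with the push of the para-hydroxyl of ring A, giving the planar para-quinone methide 17 (or its O-protonated form), so the C2 configuration inherited from the aldol is wiped out and any C2 epimer present would enter the same channel. The C7a phenol of ring B then attacks C2 in a 1,6-conjugate addition that makes the C2–O1 bond and returns ring A to a phenol; the closest known reaction type is the acid-induced cyclodehydration of 1,2-diarylpropane-1,3-diols to trans-2-aryl-3-hydroxymethyl-2,3-dihydrobenzofurans known from lignin model chemistry. The single ring closes in the 5-exo-trig mode, because the C2=C1' double bond of 17 stays outside the new five-membered ring. The new stereocentre C2 is controlled by C3 alone: ring A avoids the C9 arm in the closing transition state, and since the benzylic aryl ether can reopen under the same acid, any cis ring drains to the more stable trans (2R,3S) isomer, an outcome that an invertive displacement on syn-configured 16 could not give. The selectivity needed is the choice among oxygen nucleophiles, and the substrate secures it because the C9 hydroxyl could only give a strained four-membered ether that reopens, while high dilution in a weakly nucleophilic solvent holds back intermolecular capture by other phenols. C3 is not acidified by catalytic acid at or below room temperature, and quenching with NaHCO3 as soon as convergence is complete guards against tautomerisation of 17 that would erode it.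

**Step 11**
Reactants: 19 3,5-dihydroxybenzaldehyde
Product: 21 5-vinyl-1,3-phenylene diacetate (3,5-diacetoxystyrene), via dipotassium 5-vinylresorcinolate 20 (not isolated)
Conditions: MePPh3Br (1.5 equiv), KOt-Bu (3.6 equiv), THF, 0 °C → rt; then Ac2O (5 equiv), 0 °C → rt
Reagents that add atoms: methyltriphenylphosphonium bromide, C[P+](c1ccccc1)(c1ccccc1)c1ccccc1.[Br-]; acetic anhydride, CC(=O)OC(C)=O; potassium tert-butoxide, CC(C)(C)[O-].[K+] (potassium carried only by 20)
Why: Wittig methylenation run with enough base to carry both phenols as phenoxides, which sit meta to the formyl group and do not deactivate it, followed by O-acetylation in the same flask so that the polymerisation-prone free vinylresorcinol is never handled.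

**Step 12**
Reactants: 18 the trans 5-bromodihydrobenzofuran; 21 3,5-diacetoxystyrene
Product: 22 5-{(E)-2-[(2R,3S)-3-(hydroxymethyl)-2-(4-hydroxy-3-methoxyphenyl)-7-methoxy-2,3-dihydro-1-benzofuran-5-yl]vinyl}-1,3-phenylene diacetate
Conditions: Pd2(dba)3 (2.5 mol %), [HP(t-Bu)3]BF4 (10 mol %), Cy2NMe (2 equiv), 1,4-dioxane, 50 °C, argon
Reagents that add atoms: none
Why: Mizoroki–Heck reaction in which the bulky electron-rich phosphine lets zerovalent palladium insert into the electron-rich C5–Br bond at mild temperature, syn insertion at the unsubstituted styrene terminus and syn β-hydride elimination give the E stilbene, and the hindered amine and low temperature spare the C2–O1 bond and limit acetyl transfer, which the last step would erase in any case.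

**Step 13**
Reactants: 22 the stilbene diacetate
Product: 23 gnetofuran A
Conditions: K2CO3 (0.2 equiv), degassed MeOH, 0 °C → rt, argon; then NH4Cl (aq)
Reagents that add atoms: none
Why: Base-catalysed transesterification (Zemplén-type methanolysis) of the aryl acetates, fast with catalytic carbonate, which leaves both stereocentres, the E alkene and the dihydrofuran ring untouched.

**Compound list**

1 | 4-bromo-2-methoxyphenol | COc1cc(Br)ccc1O | starting material
2 | 4-bromo-2-iodo-6-methoxyphenol | Oc1c(OC)cc(Br)cc1I | intermediate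
3 | 2-(allyloxy)-5-bromo-1-iodo-3-methoxybenzene | C=CCOc1c(OC)cc(Br)cc1I | intermediate
4 | diethyl malonate | CCOC(=O)CC(=O)OCC | starting material
5 | diethyl 2-[2-(allyloxy)-5-bromo-3-methoxyphenyl]propanedioate | CCOC(=O)C(C(=O)OCC)c1cc(Br)cc(OC)c1OCC=C | intermediate
6 | 2-[2-(allyloxy)-5-bromo-3-methoxyphenyl]propanedioic acid (formed in the flask) | OC(=O)C(C(=O)O)c1cc(Br)cc(OC)c1OCC=C | intermediate
7 | 2-[2-(allyloxy)-5-bromo-3-methoxyphenyl]acetic acid | OC(=O)Cc1cc(Br)cc(OC)c1OCC=C | intermediate
8 | (R)-4-benzyl-1,3-oxazolidin-2-one | O=C1N[C@H](Cc2ccccc2)CO1 | starting material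
9 | 2-[2-(allyloxy)-5-bromo-3-methoxyphenyl]acetic pivalic anhydride (formed in the flask) | CC(C)(C)C(=O)OC(=O)Cc1cc(Br)cc(OC)c1OCC=C | intermediate
10 | (R)-3-{2-[2-(allyloxy)-5-bromo-3-methoxyphenyl]acetyl}-4-benzyl-1,3-oxazolidin-2-one | O=C(Cc1cc(Br)cc(OC)c1OCC=C)N1C(=O)OC[C@H]1Cc1ccccc1 | intermediate
11 | vanillin | COc1cc(C=O)ccc1O | starting material
12 | 4-(allyloxy)-3-methoxybenzaldehyde | COc1cc(C=O)ccc1OCC=C | intermediate
13 | (Z)-dibutylboron enolate of 10 (formed in the flask) | CCCCB(CCCC)O/C(=C\c1cc(Br)cc(OC)c1OCC=C)N1C(=O)OC[C@H]1Cc1ccccc1 | intermediate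
14 | (R)-3-{(2R,3R)-2-[2-(allyloxy)-5-bromo-3-methoxyphenyl]-3-[4-(allyloxy)-3-methoxyphenyl]-3-hydroxypropanoyl}-4-benzyl-1,3-oxazolidin-2-one | O=C([C@@H]([C@@H](O)c1ccc(OCC=C)c(OC)c1)c1cc(Br)cc(OC)c1OCC=C)N1C(=O)OC[C@H]1Cc1ccccc1 | intermediate
15 | (1R,2S)-2-[2-(allyloxy)-5-bromo-3-methoxyphenyl]-1-[4-(allyloxy)-3-methoxyphenyl]propane-1,3-diol | COc1cc([C@H](O)[C@H](CO)c2cc(Br)cc(OC)c2OCC=C)ccc1OCC=C | intermediate
16 | (1R,2S)-2-(5-bromo-2-hydroxy-3-methoxyphenyl)-1-(4-hydroxy-3-methoxyphenyl)propane-1,3-diol | COc1cc([C@H](O)[C@H](CO)c2cc(Br)cc(OC)c2O)ccc1O | intermediate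
17 | 4-[(2S)-2-(5-bromo-2-hydroxy-3-methoxyphenyl)-3-hydroxypropylidene]-2-methoxycyclohexa-2,5-dien-1-one (formed in the flask) | COC1=CC(=C[C@H](CO)c2cc(Br)cc(OC)c2O)C=CC1=O | intermediate
18 | 4-[(2R,3S)-5-bromo-3-(hydroxymethyl)-7-methoxy-2,3-dihydro-1-benzofuran-2-yl]-2-methoxyphenol | COc1cc([C@@H]2Oc3c(OC)cc(Br)cc3[C@H]2CO)ccc1O | intermediate
19 | 3,5-dihydroxybenzaldehyde | O=Cc1cc(O)cc(O)c1 | starting material
20 | dipotassium 5-vinylbenzene-1,3-diolate (formed in the flask) | C=Cc1cc([O-])cc([O-])c1.[K+].[K+] | intermediate
21 | 5-vinyl-1,3-phenylene diacetate | C=Cc1cc(OC(C)=O)cc(OC(C)=O)c1 | intermediate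
22 | 5-{(E)-2-[(2R,3S)-3-(hydroxymethyl)-2-(4-hydroxy-3-methoxyphenyl)-7-methoxy-2,3-dihydro-1-benzofuran-5-yl]vinyl}-1,3-phenylene diacetate | COc1cc([C@@H]2Oc3c(OC)cc(/C=C/c4cc(OC(C)=O)cc(OC(C)=O)c4)cc3[C@H]2CO)ccc1O | intermediate
23 | gnetofuran A, 5-{(E)-2-[(2R,3S)-3-(hydroxymethyl)-2-(4-hydroxy-3-methoxyphenyl)-7-methoxy-2,3-dihydro-1-benzofuran-5-yl]vinyl}benzene-1,3-diol | COc1cc([C@@H]2Oc3c(OC)cc(/C=C/c4cc(O)cc(O)c4)cc3[C@H]2CO)ccc1O | target

Total step count: 13.
Longest linear sequence: 11 steps (steps 1–5, 7–10, 12, 13).

**Steps most likely to fail**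

**Step 10.**
- **Risk:** Other phenols may capture the quinone methide intermolecularly. The C9 arm may be lost by fragmentation. The configuration at C3 may slowly erode through tautomerisation while acid is present.
- **Fallback:** It sets out from 16 and separates activation from ring closure.
  - TMSBr in CH2Cl2/1,4-dioxane at 0 °C exchanges only the benzylic C2 hydroxyl for bromide. This gives 4-bromo-2-[(2S)-1-bromo-3-hydroxy-1-(4-hydroxy-3-methoxyphenyl)propan-2-yl]-6-methoxyphenol F1.
  - Shaking this solution with saturated aqueous NaHCO3 removes HBr by 1,6-elimination. That releases 17 in an acid-free organic phase, where the ring B phenol closes the ring.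
- **Return:** The fallback comes back to the route at 18.

**Step 7.**
- **Risk:** A hindered, aryl-stabilised enolate may add sluggishly or reversibly to an electron-rich aldehyde, and facial selectivity would erode with it.
- **Fallback:** It sets C3 by enzymatic desymmetrisation and makes the C2–C3 bond by aryl-metal addition, setting out from 5 and, for ring A, from 1.
  - LiAlH4 (THF, 0 °C) reduces 5 to the prochiral 2-[2-(allyloxy)-5-bromo-3-methoxyphenyl]propane-1,3-diol F2.
  - Lipase-catalysed monoacetylation (Burkholderia cepacia lipase, vinyl acetate, t-BuOMe) is screened for the (S)-monoacetate F3.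
  - TBSCl/imidazole gives the silyl ether acetate F4, and K2CO3/MeOH gives the primary alcohol F5.
  - Buffered Dess–Martin oxidation gives the α-aryl aldehyde F6. Its β-silyloxy group resists elimination better than an acetate would, and it is used at once at −78 °C.
  - In parallel, 1 is allylated to 1-(allyloxy)-4-bromo-2-methoxybenzene F7 and converted with Mg turnings in THF into the aryl Grignard reagent F8.
  - F8 adds to F6 to give the C2-epimeric silyl-protected carbinols F9.
- **Return:** TBAF brings the fallback back to the route at 15, now accompanied by its C2 epimer F10. Step 9 turns the pair into 16 and its C2 epimer F11, and step 10 merges both into 18.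

**Step 12.**
- **Risk:** Oxidative addition into the electron-rich bromide may be slow. The free phenol may inhibit the catalyst. Prolonged heating with base may reopen the C2–O1 bond.
- **Fallback:** It sets out from 21.
  - Cross-metathesis with vinylboronic acid pinacol ester (second-generation Grubbs catalyst, CH2Cl2, 40 °C) gives the (E)-styrylboronic acid pinacol ester F12.
  - Suzuki–Miyaura coupling of this boronate with 18 (Pd(dppf)Cl2, CsF, 1,4-dioxane, 70 °C) forms the same C5–vinyl bond by transmetalation instead of carbopalladation, with the E geometry fixed beforehand.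
- **Return:** The fallback comes back to the route at 22.

**Further compounds**

F1 | step 10 | 4-bromo-2-[(2S)-1-bromo-3-hydroxy-1-(4-hydroxy-3-methoxyphenyl)propan-2-yl]-6-methoxyphenol (both C2 epimers) | COc1cc(C(Br)[C@H](CO)c2cc(Br)cc(OC)c2O)ccc1O
F2 | step 7 | 2-[2-(allyloxy)-5-bromo-3-methoxyphenyl]propane-1,3-diol | OCC(CO)c1cc(Br)cc(OC)c1OCC=C
F3 | step 7 | (S)-2-[2-(allyloxy)-5-bromo-3-methoxyphenyl]-3-hydroxypropyl acetate | CC(=O)OC[C@H](CO)c1cc(Br)cc(OC)c1OCC=C
F4 | step 7 | (R)-2-[2-(allyloxy)-5-bromo-3-methoxyphenyl]-3-[(tert-butyldimethylsilyl)oxy]propyl acetate | CC(=O)OC[C@H](CO[Si](C)(C)C(C)(C)C)c1cc(Br)cc(OC)c1OCC=C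
F5 | step 7 | (R)-2-[2-(allyloxy)-5-bromo-3-methoxyphenyl]-3-[(tert-butyldimethylsilyl)oxy]propan-1-ol | OC[C@H](CO[Si](C)(C)C(C)(C)C)c1cc(Br)cc(OC)c1OCC=C
F6 | step 7 | (S)-2-[2-(allyloxy)-5-bromo-3-methoxyphenyl]-3-[(tert-butyldimethylsilyl)oxy]propanal | O=C[C@H](CO[Si](C)(C)C(C)(C)C)c1cc(Br)cc(OC)c1OCC=C
F7 | step 7 | 1-(allyloxy)-4-bromo-2-methoxybenzene | C=CCOc1ccc(Br)cc1OC
F8 | step 7 | [4-(allyloxy)-3-methoxyphenyl]magnesium bromide | C=CCOc1ccc([Mg]Br)cc1OC
F9 | step 7 | (2S)-2-[2-(allyloxy)-5-bromo-3-methoxyphenyl]-1-[4-(allyloxy)-3-methoxyphenyl]-3-[(tert-butyldimethylsilyl)oxy]propan-1-ol (both C2 epimers) | COc1cc(C(O)[C@H](CO[Si](C)(C)C(C)(C)C)c2cc(Br)cc(OC)c2OCC=C)ccc1OCC=C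
F10 | step 7 | (1S,2S)-2-[2-(allyloxy)-5-bromo-3-methoxyphenyl]-1-[4-(allyloxy)-3-methoxyphenyl]propane-1,3-diol | COc1cc([C@@H](O)[C@H](CO)c2cc(Br)cc(OC)c2OCC=C)ccc1OCC=C
F11 | step 7 | (1S,2S)-2-(5-bromo-2-hydroxy-3-methoxyphenyl)-1-(4-hydroxy-3-methoxyphenyl)propane-1,3-diol | COc1cc([C@@H](O)[C@H](CO)c2cc(Br)cc(OC)c2O)ccc1O
F12 | step 12 | 5-[(E)-2-(4,4,5,5-tetramethyl-1,3,2-dioxaborolan-2-yl)vinyl]-1,3-phenylene diacetate | CC(=O)Oc1cc(/C=C/B2OC(C)(C)C(C)(C)O2)cc(OC(C)=O)c1
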